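**Strategy.** C4 of the upper flavan is a doubly benzylic methine held between two resorcinol-type rings: ring A (C4a lies para to the C7 oxygen, ortho to O1) and ring D of the fisetinidol unit (its C6 lies para to O1, ortho to the C7 oxygen). Both aryl–C4 bonds are therefore traced back to one aldehyde-level carbon. The key step treats the open-chain threo aryloxy hydroxy acetal 7 with acid and benzylated (−)-fisetinidol 9: the oxocarbenium ion is captured by C4a, closing ring C, and the resulting flavan-4-yl cation is arylated by ring D anti to O3. C3 is inverted afterwards through the ketone.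

Key step: step 6

Assumption: (−)-fisetinidol (8), the (2R,3S)-flavan-3-ol of quebracho and black-wattle extracts, is taken as a purchasable natural-product building block.
Convention: on ring C the α-face is the face that carries the C2 aryl group; ring D is the resorcinol ring of the fisetinidol unit.

Step 1
Reactants: 1 1-(benzyloxy)-4-iodobenzene; 2 3,3-diethoxyprop-1-yne
Product: 3 1-(benzyloxy)-4-(3,3-diethoxyprop-1-yn-1-yl)benzene
Conditions: PdCl2(PPh3)2 (2 mol %), CuI (4 mol %), Et3N, THF, rt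
Reagents that add atoms: none
Why: Sonogashira coupling of an aryl iodide with a terminal alkyne; acetal and benzyl ether are inert to the amine base.

Step 2
Reactants: 3 1-(benzyloxy)-4-(3,3-diethoxyprop-1-yn-1-yl)benzene
Product: 4 (Z)-1-(benzyloxy)-4-(3,3-diethoxyprop-1-en-1-yl)benzene
Conditions: H2 (1 atm), Pd/CaCO3 poisoned with Pb(OAc)2 (Lindlar catalyst), quinoline, EtOAc, rt
Reagents that add atoms: none
Why: Lindlar semihydrogenation adds H2 syn and should stop at the (Z)-alkene, leaving the benzyl ether intact.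

Step 3
Reactants: 4 (Z)-1-(benzyloxy)-4-(3,3-diethoxyprop-1-en-1-yl)benzene
Product: 5 (2S,3S)-2-[4-(benzyloxy)phenyl]-3-(diethoxymethyl)oxirane (cis)
Conditions: aq. NaOCl (pH 11.3), (S,S)-(salen)MnCl [(S,S)-N,N'-bis(3,5-di-tert-butylsalicylidene)-1,2-cyclohexanediaminatomanganese chloride, trivalent manganese] (5 mol %), 4-phenylpyridine N-oxide (20 mol %), CH2Cl2, 0 °C
Reagents that add atoms: sodium hypochlorite, [Na+].[O-]Cl
Why: Jacobsen epoxidation, for which conjugated cis-disubstituted alkenes are the best substrate class; the (S,S)-ligand should direct oxo transfer to the face giving the (2S,3S)-cis-epoxide, which sets both carbons under catalyst control.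

Step 4
Reactants: 5 (2S,3S)-2-[4-(benzyloxy)phenyl]-3-(diethoxymethyl)oxirane; 6 3-(benzyloxy)phenol
Product: 7 (2S,3R)-3-[3-(benzyloxy)phenoxy]-3-[4-(benzyloxy)phenyl]-1,1-diethoxypropan-2-ol (threo)
Conditions: 6 (1.5 equiv), Cs2CO3 (0.2 equiv), DMF, 80 °C
Reagents that add atoms: none
Why: SN2 opening of the aryl epoxide by phenoxide at the benzylic carbon (activated by the 4-benzyloxyphenyl group, whereas the other carbon is deactivated and shielded by the acetal) with inversion, so the cis-epoxide gives the threo aryloxy alcohol: the future C2 is set by inversion and the future C3 is retained.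

Step 5
Reactants: 8 (−)-fisetinidol, (2R,3S)-2-(3,4-dihydroxyphenyl)chromane-3,7-diol
Product: 9 (2R,3S)-3,7-bis(benzyloxy)-2-[3,4-bis(benzyloxy)phenyl]chromane
Conditions: NaH (4.5 equiv), BnBr (4.5 equiv), DMF, 0 °C → rt
Reagents that add atoms: benzyl bromide, BrCc1ccccc1
Why: Williamson etherification of the three phenols and the secondary alcohol without touching a stereocenter; capping O3 of this unit leaves the upper C3 hydroxyl as the only alcohol to be oxidised in step 7.

Step 6
Reactants: 7 (2S,3R)-3-[3-(benzyloxy)phenoxy]-3-[4-(benzyloxy)phenyl]-1,1-diethoxypropan-2-ol; 9 (2R,3S)-3,7-bis(benzyloxy)-2-[3,4-bis(benzyloxy)phenyl]chromane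
Product: 11 (2R,3R,4R)-7-(benzyloxy)-2-[4-(benzyloxy)phenyl]-4-{(2R,3S)-3,7-bis(benzyloxy)-2-[3,4-bis(benzyloxy)phenyl]chroman-6-yl}chroman-3-ol, via 4-ethoxyflavan-3-ol 10 (not isolated)
Conditions: 9 (3 equiv), TMSOTf (0.3 equiv), 4 Å MS, CH2Cl2, −78 → −30 °C; Et3N quench
Reagents that add atoms: none
Why: TMSOTf ionises the diethyl acetal to an oxocarbenium ion at C4, which the ring A carbon para to the benzyloxy group attacks (6-exo-trig Friedel–Crafts closure of ring C, forming C4–C4a) to give 10; a second ionisation gives the ring-A-stabilised flavan-4-yl cation, which C6 of 9 captures. The closest known reaction types are the acid-promoted cyclisation of aryloxy acetals to 4-alkoxychromans and the Lewis-acid coupling of 4-alkoxyflavans with flavan-3-ols used for proanthocyanidins. The C4 configuration formed in the ring closure is erased on ionisation; the final one is set by the 2,3-cis cation, whose pseudo-axial 3α-oxygen leaves only the β-face open, so ring D enters anti to O3 (3,4-trans, C4 as in the target). Should 9 add to the oxocarbenium ion first, ring C is still closed by the same bond and allylic strain in the ring-D-stabilised cation leads to the same 3,4-trans product. The step needs ring closure ahead of intermolecular capture (six-membered tether), closure para and not ortho to the ring A benzyloxy group (the ortho site lies between two oxygens), and attack through C6 and not C8 of 9 (C8 is flanked by both oxygens); excess 9 should suppress self-condensation.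

Step 7
Reactants: 11 (2R,3R,4R)-7-(benzyloxy)-2-[4-(benzyloxy)phenyl]-4-{(2R,3S)-3,7-bis(benzyloxy)-2-[3,4-bis(benzyloxy)phenyl]chroman-6-yl}chroman-3-ol
Product: 12 (2R,4R)-7-(benzyloxy)-2-[4-(benzyloxy)phenyl]-4-{(2R,3S)-3,7-bis(benzyloxy)-2-[3,4-bis(benzyloxy)phenyl]chroman-6-yl}chroman-3-one (2,4-trans)
Conditions: Dess–Martin periodinane (1.5 equiv), CH2Cl2, 0 °C → rt
Reagents that add atoms: none
Why: Dess–Martin oxidation of the only free (axial) secondary alcohol under near-neutral conditions that should not enolise the ketone, so C2 and C4 keep their configuration.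

Step 8
Reactants: 12 (2R,4R)-7-(benzyloxy)-2-[4-(benzyloxy)phenyl]-4-{(2R,3S)-3,7-bis(benzyloxy)-2-[3,4-bis(benzyloxy)phenyl]chroman-6-yl}chroman-3-one
Product: 13 (2R,3S,4R)-7-(benzyloxy)-2-[4-(benzyloxy)phenyl]-4-{(2R,3S)-3,7-bis(benzyloxy)-2-[3,4-bis(benzyloxy)phenyl]chroman-6-yl}chroman-3-ol (2,3-trans-3,4-cis)
Conditions: NaBH4, CeCl3·7H2O, THF/MeOH, −78 °C
Reagents that add atoms: none
Why: Luche reduction: in the half-chair with the C2 aryl group equatorial and the C4 aryl group axial on the β-face, hydride should enter axially from the open α-face, anti to the C4 aryl group, giving the equatorial 3β-alcohol and thus the 2,3-trans-3,4-cis array.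

Step 9
Reactants: 13 (2R,3S,4R)-7-(benzyloxy)-2-[4-(benzyloxy)phenyl]-4-{(2R,3S)-3,7-bis(benzyloxy)-2-[3,4-bis(benzyloxy)phenyl]chroman-6-yl}chroman-3-ol
Product: 14 (2R,3S,4S)-4-[(2R,3S)-2-(3,4-dihydroxyphenyl)-3,7-dihydroxychroman-6-yl]-2-(4-hydroxyphenyl)chromane-3,7-diol (CNP0243811.3)
Conditions: H2 (1 atm), Pd(OH)2/C, THF/MeOH/H2O, rt
Reagents that add atoms: none
Why: Hydrogenolysis of all six benzyl ethers; the cyclic C2–O1 bonds and the diarylmethine C4 should survive these neutral conditions, and the C4 descriptor changes from R to S only because the priorities change on debenzylation.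

**Compound list**

1 | 1-(benzyloxy)-4-iodobenzene | Ic1ccc(OCc2ccccc2)cc1 | starting material
2 | 3,3-diethoxyprop-1-yne | C#CC(OCC)OCC | starting material
3 | 1-(benzyloxy)-4-(3,3-diethoxyprop-1-yn-1-yl)benzene | CCOC(OCC)C#Cc1ccc(OCc2ccccc2)cc1 | intermediate
4 | (Z)-1-(benzyloxy)-4-(3,3-diethoxyprop-1-en-1-yl)benzene | CCOC(OCC)/C=C\c1ccc(OCc2ccccc2)cc1 | intermediate
5 | (2S,3S)-2-[4-(benzyloxy)phenyl]-3-(diethoxymethyl)oxirane | c1ccccc1COc1ccc(cc1)[C@@H]1O[C@@H]1C(OCC)OCC | intermediate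
6 | 3-(benzyloxy)phenol | Oc1cccc(OCc2ccccc2)c1 | starting material
7 | (2S,3R)-3-[3-(benzyloxy)phenoxy]-3-[4-(benzyloxy)phenyl]-1,1-diethoxypropan-2-ol | c1ccccc1COc1ccc(cc1)[C@@H](Oc1cccc(OCc2ccccc2)c1)[C@H](O)C(OCC)OCC | intermediate
8 | (−)-fisetinidol, (2R,3S)-2-(3,4-dihydroxyphenyl)chromane-3,7-diol | Oc1ccc2c(c1)O[C@H](c1ccc(O)c(O)c1)[C@@H](O)C2 | starting material
9 | (2R,3S)-3,7-bis(benzyloxy)-2-[3,4-bis(benzyloxy)phenyl]chromane | C(c1ccccc1)Oc1ccc2c(c1)O[C@H](c1ccc(OCc3ccccc3)c(OCc3ccccc3)c1)[C@@H](OCc1ccccc1)C2 | intermediate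
10 | (2R,3R)-7-(benzyloxy)-2-[4-(benzyloxy)phenyl]-4-ethoxychroman-3-ol (2,3-cis, both C4 epimers) | c1ccccc1COc1ccc(cc1)[C@H]2Oc3cc(OCc4ccccc4)ccc3C(OCC)[C@H]2O | intermediate
11 | (2R,3R,4R)-7-(benzyloxy)-2-[4-(benzyloxy)phenyl]-4-{(2R,3S)-3,7-bis(benzyloxy)-2-[3,4-bis(benzyloxy)phenyl]chroman-6-yl}chroman-3-ol | c1ccccc1COc1ccc(cc1)[C@H]2Oc3cc(OCc4ccccc4)ccc3[C@H](c5cc6c(cc5OCc4ccccc4)O[C@H](c4ccc(OCc7ccccc7)c(OCc7ccccc7)c4)[C@@H](OCc4ccccc4)C6)[C@H]2O | intermediate
12 | (2R,4R)-7-(benzyloxy)-2-[4-(benzyloxy)phenyl]-4-{(2R,3S)-3,7-bis(benzyloxy)-2-[3,4-bis(benzyloxy)phenyl]chroman-6-yl}chroman-3-one | c1ccccc1COc1ccc(cc1)[C@H]2Oc3cc(OCc4ccccc4)ccc3[C@H](c5cc6c(cc5OCc4ccccc4)O[C@H](c4ccc(OCc7ccccc7)c(OCc7ccccc7)c4)[C@@H](OCc4ccccc4)C6)C2=O | intermediate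
13 | (2R,3S,4R)-7-(benzyloxy)-2-[4-(benzyloxy)phenyl]-4-{(2R,3S)-3,7-bis(benzyloxy)-2-[3,4-bis(benzyloxy)phenyl]chroman-6-yl}chroman-3-ol | c1ccccc1COc1ccc(cc1)[C@H]2Oc3cc(OCc4ccccc4)ccc3[C@H](c5cc6c(cc5OCc4ccccc4)O[C@H](c4ccc(OCc7ccccc7)c(OCc7ccccc7)c4)[C@@H](OCc4ccccc4)C6)[C@@H]2O | intermediate
14 | (2R,3S,4S)-4-[(2R,3S)-2-(3,4-dihydroxyphenyl)-3,7-dihydroxychroman-6-yl]-2-(4-hydroxyphenyl)chromane-3,7-diol | Oc1ccc([C@H]2Oc3cc(O)ccc3[C@H](c3cc4c(cc3O)O[C@H](c3ccc(O)c(O)c3)[C@@H](O)C4)[C@@H]2O)cc1 | target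

**Step count.** Total: 9 steps. Longest linear sequence: 8 steps (steps 1–4, then 6–9).

**Steps most likely to fail**

Step 6. The flavan-4-yl cation may condense with ring A of 10 or of 11 (oligomer formation), 9 may react through C8, or the oxocarbenium ion may be arylated twice before ring closure. The fallback sets out from 7 and separates ring closure from coupling. BF3·OEt2 and benzyl mercaptan in CH2Cl2 at −40 °C should close ring C by the same C4–C4a bond and trap the cation as (2R,3S,4S)-7-(benzyloxy)-2-[4-(benzyloxy)phenyl]-4-(benzylsulfanyl)chroman-3-ol F1, which is purified. Thiophilic activation of the thioether with AgBF4 in THF at 0 °C in the presence of 9 then releases the cation slowly and should give 11, where the route is rejoined.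

Step 3. The radical intermediate of oxo transfer may rotate before ring closure (cis-to-trans leakage), and enantioselectivity may erode with this electron-rich styrene. The fallback sets out from 4 and uses the enantiopure fisetinidol unit as resolving element. Dimethyldioxirane in acetone at 0 °C, a concerted and stereospecific oxidant, should give the racemic cis-epoxide, that is 5 together with (2R,3R)-2-[4-(benzyloxy)phenyl]-3-(diethoxymethyl)oxirane F2. The conditions of step 4 then give 7 together with (2R,3S)-3-[3-(benzyloxy)phenoxy]-3-[4-(benzyloxy)phenyl]-1,1-diethoxypropan-2-ol F3. The conditions of step 6 convert the pair into 11 and the diastereomeric dimer (2S,3S,4S)-7-(benzyloxy)-2-[4-(benzyloxy)phenyl]-4-{(2R,3S)-3,7-bis(benzyloxy)-2-[3,4-bis(benzyloxy)phenyl]chroman-6-yl}chroman-3-ol F4, which are separated by chromatography; the route is rejoined at 11.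

Step 8. Hydride may be delivered to the β-face, or the ketone may enolise towards C4 or C2 before reduction, with loss of configuration. The fallback sets out from 11 and avoids the ketone. Mitsunobu inversion (4-nitrobenzoic acid, PPh3, DIAD, toluene, 0 °C → rt) should give (2R,3S,4R)-7-(benzyloxy)-2-[4-(benzyloxy)phenyl]-4-{(2R,3S)-3,7-bis(benzyloxy)-2-[3,4-bis(benzyloxy)phenyl]chroman-6-yl}chroman-3-yl 4-nitrobenzoate F5; elimination towards C2 is the main hazard. Methanolysis (K2CO3, MeOH/THF, rt) then gives 13, where the route is rejoined.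

**Further compounds**

F1 | step 6 | (2R,3S,4S)-7-(benzyloxy)-2-[4-(benzyloxy)phenyl]-4-(benzylsulfanyl)chroman-3-ol | c1ccccc1COc1ccc(cc1)[C@H]2Oc3cc(OCc4ccccc4)ccc3[C@H](SCc4ccccc4)[C@H]2O
F2 | step 3 | (2R,3R)-2-[4-(benzyloxy)phenyl]-3-(diethoxymethyl)oxirane | c1ccccc1COc1ccc(cc1)[C@H]1O[C@H]1C(OCC)OCC
F3 | step 3 | (2R,3S)-3-[3-(benzyloxy)phenoxy]-3-[4-(benzyloxy)phenyl]-1,1-diethoxypropan-2-ol | c1ccccc1COc1ccc(cc1)[C@H](Oc1cccc(OCc2ccccc2)c1)[C@@H](O)C(OCC)OCC
F4 | step 3 | (2S,3S,4S)-7-(benzyloxy)-2-[4-(benzyloxy)phenyl]-4-{(2R,3S)-3,7-bis(benzyloxy)-2-[3,4-bis(benzyloxy)phenyl]chroman-6-yl}chroman-3-ol | c1ccccc1COc1ccc(cc1)[C@@H]2Oc3cc(OCc4ccccc4)ccc3[C@@H](c5cc6c(cc5OCc4ccccc4)O[C@H](c4ccc(OCc7ccccc7)c(OCc7ccccc7)c4)[C@@H](OCc4ccccc4)C6)[C@@H]2O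
F5 | step 8 | (2R,3S,4R)-7-(benzyloxy)-2-[4-(benzyloxy)phenyl]-4-{(2R,3S)-3,7-bis(benzyloxy)-2-[3,4-bis(benzyloxy)phenyl]chroman-6-yl}chroman-3-yl 4-nitrobenzoate | c1ccccc1COc1ccc(cc1)[C@H]2Oc3cc(OCc4ccccc4)ccc3[C@H](c5cc6c(cc5OCc4ccccc4)O[C@H](c4ccc(OCc7ccccc7)c(OCc7ccccc7)c4)[C@@H](OCc4ccccc4)C6)[C@@H]2OC(=O)c1ccc(cc1)[N+](=O)[O-]
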